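**Remark on the chemistry.** The two stereocentres of the target are R and S on a constitutionally symmetric chain, so the compound is the achiral meso diastereomer. "Single stereoisomer" is therefore taken to mean the meso form free of the racemic (R,R)/(S,S) pair, and only relative configuration has to be controlled.

## The problem

- Target 11, 4,4′-[(2R,3S)-2,3-dimethylbutane-1,4-diyl]bis(2,6-dimethoxyphenol), is a dibenzylbutane lignan. Two syringyl rings are joined by an open chain ArC7H2–C8H(C9H3)–C8′H(C9′H3)–C7′H2Ar, and there is no ring besides the two arenes.
- The only stereocentres are C8 and C8′. Because the two halves are identical, the R,S pair is meso, and the task is to exclude the racemic diastereomer.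
- In a flexible chain whose substituents are methyl and arylmethyl, neither centre can be expected to direct the other usefully. Both should therefore be set in one stereospecific event.
- The 2,6-dimethoxyphenols are easily oxidised, and a benzylic leaving group para to a free phenol would ionise towards a quinone methide. The phenols must stay masked until the last step, and the mask must leave under neutral, non-oxidising conditions.
- The enabling feature is that the meso pair C8/C8′ is exactly what same-face addition of H2 to a Z-configured C8=C8′ double bond delivers.
- The C9–C8–C8′–C9′ unit of that alkene is 2-butyne (1), so both methyl groups come with the alkyne and a cis-difunctionalisation fixes the geometry.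
- The two bonds C7–C8 and C7′–C8′ are identical, so one benzylic electrophile can form both in a single two-directional operation.

## Retrosynthesis

**11 ⇒ 10.** The two phenolic O–H bonds are traced back to O-benzyl ethers in (2R,3S)-1,4-bis[4-(benzyloxy)-3,5-dimethoxyphenyl]-2,3-dimethylbutane (10). Benzyl is preferred to silyl or acyl groups, which would not survive hot aqueous carbonate in the coupling. It is preferred to acetal groups, whose removal would put acid on an electron-rich arene. The forward reaction only has to cleave two aryl benzyl ethers on a saturated, stereochemically inert chain.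

**10 ⇒ 9.** The C8–H and C8′–H bonds are cut, turning the meso pair into the geometry of (Z)-1,4-bis[4-(benzyloxy)-3,5-dimethoxyphenyl]-2,3-dimethylbut-2-ene (9). Setting the two centres one after the other with auxiliaries would spend absolute stereocontrol on an achiral target. This cut removes both stereocentres at once and stores their relationship in a double bond. The forward reaction must deliver both hydrogens to one face before the double bond can move.

**9 ⇒ 3 + two 7 (through 8).** The bonds C7–C8 and C7′–C8′ are cut. The fragments are (Z)-2,3-bis(4,4,5,5-tetramethyl-1,3,2-dioxaborolan-2-yl)but-2-ene (3) and two molecules of 2-(benzyloxy)-5-(bromomethyl)-1,3-dimethoxybenzene (7). The mono-benzylated alkenyl boronate 8 lies on the way.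
- Cutting C8=C8′ instead (reductive coupling of two arylacetone units) would give no control of alkene geometry.
- Cutting aryl–C7 would require a geometrically pure Z-1,4-difunctional 2,3-dimethylbutene.
- The chosen cut reduces a C36 alkene to a C4 and a C16 piece. It asks for two palladium-catalysed couplings that keep the cis arrangement inherited from 3.
- A benzyl bromide is a good partner because its palladium intermediate has no β-hydrogen.

**3 ⇒ 1 + 2.** The two C–B bonds are cut to give 2-butyne (1) and bis(pinacolato)diboron (2). Metal-catalysed addition of a B–B bond across an alkyne is suprafacial, so the Z geometry is guaranteed by mechanism. Both precursors are achiral commodity chemicals.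

**7 ⇒ 6 ⇒ 5 ⇒ 4.** The C–Br bond is traced to the alcohol [4-(benzyloxy)-3,5-dimethoxyphenyl]methanol (6). The alcohol comes from the aldehyde 4-(benzyloxy)-3,5-dimethoxybenzaldehyde (5), and the O-benzyl bond leads to syringaldehyde (4). Syringaldehyde already carries the full oxygenation pattern and the benzylic carbon C7. Only functional-group changes are needed, each routine for this arene.

## Roads not taken

**Alternative 1:**
- Cut: the methyl C9′ is removed from C8′ and the benzylic carbon C7 from C8 of a five-membered template, 5-[4-(benzyloxy)-3,5-dimethoxyphenyl]furan-2(5H)-one (A1). In A1, C9 is the lactone carbonyl and C7′ the aryl-bearing ring carbon.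
- Forward key step: a methyl cuprate adds to C8′ anti to the aryl group. The enolate is then benzylated at C8 with bromide 7, anti to the new methyl, to give the trans,trans-lactone A2 in one tandem operation.
- Merits: each new substituent enters trans to its neighbour on a rigid ring. The 3,4-trans relation of A2 corresponds to the meso relation of C8/C8′ once the ring is opened and reduced. No migration-prone alkene is involved.
- Weak points: A2 carries two oxygen functions that the target lacks. The lactone must be reduced, the benzylic C7′–O bond hydrogenolysed and the primary C9 alcohol deoxygenated to methyl, in addition to the steps needed to reach A1. The two identical halves are built by unrelated chemistry, so the symmetry is unused. Cuprate-derived enolates are often slow to alkylate with benzyl halides.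
- Comparison: the ring-based stereocontrol of A2 is arguably more firmly grounded than hydrogenation of a tetrasubstituted alkene. The chosen plan sets against this roughly half the number of operations, no redox corrections, and one electrophile used twice.

**Alternative 2:**
- Cut: the methyl carbons C9 and C9′ are removed from C8 and C8′. Each is traced to a boron on the Z-disubstituted alkene (Z)-1,4-bis[4-(benzyloxy)-3,5-dimethoxyphenyl]but-2-ene (A3).
- Forward key step: syn-diboration of A3 with 2 gives the meso vicinal bis(boronate) A4 in the flask. Two one-carbon homologations with a chloromethyl carbenoid, each a 1,2-migration with retention, then give meso-1,4-bis(pinacolboryl)-2,3-bis[4-(benzyloxy)-3,5-dimethoxybenzyl]butane (A5).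
- Merits: the stereodefining addition is on a 1,2-disubstituted alkene, a much easier substrate than a tetrasubstituted one. No hydrogenation catalyst that could move a double bond is needed. In this respect the alternative is better than the chosen plan.
- Weak points: A3 must itself be made geometrically pure. The carbenoid cannot distinguish the secondary boronates of A4 from the primary ones of A5, so under- and over-homologation are likely in a double process. The end-game must replace two unactivated primary C–B bonds in A5 by C–H, which is not routine for alkyl pinacol boronates.
- Comparison: the chosen plan gets both methyls free with 1 and needs no end-game on boron. It pays for this with a hydrogenation that must not isomerise 9.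

**Alternative 3:**
- Cut: the two aryl–C7 bonds. All stereochemistry is bought with meso-2,3-dimethylbutane-1,4-diyl bis(4-methylbenzenesulfonate) (A7).
- Forward key step: two equivalents of [4-(benzyloxy)-3,5-dimethoxyphenyl]magnesium bromide (A6) displace both primary tosylates of A7 under copper catalysis. The product A8 is identical with 10.
- Merits: no stereocentre is formed or touched, so the meso configuration cannot erode. From A7 the target is two operations away. In stereochemical certainty this road is better than the chosen one, and in step count it is at least as good.
- Weak points: the outcome depends on the supply and diastereomeric purity of the meso C6 core. Any racemic diastereomer in A7 would be carried into A8 and be hard to remove. Both electrophilic carbons of A7 are β-branched, which slows substitution and gives room for mono-coupling and Grignard homocoupling. A6 needs an aryl bromide that is not a direct derivative of syringaldehyde.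
- Comparison: this is the strongest competitor. The chosen plan sets three things against it. It relies only on achiral commodity materials. Its coupling uses an unhindered benzyl bromide without β-hydrogens. The geometry of 9 can be checked before the stereocentres are committed.

Key step: step 5

## Route

Step 1
Reactants: 1 2-butyne; 2 bis(pinacolato)diboron
Product: 3 (Z)-2,3-bis(4,4,5,5-tetramethyl-1,3,2-dioxaborolan-2-yl)but-2-ene
Conditions: Pt(PPh3)4 (3 mol %), 1 in excess, DMF, 80 °C, sealed tube
Reagents that add atoms: none
Why: Platinum(0)-catalysed alkyne diboration: oxidative addition of the B–B bond, syn insertion of the alkyne into Pt–B and reductive elimination put both boryl groups on the same side, so only the cis (Z) bis(boronate) can form; unactivated dialkylalkynes are standard substrates and the low-boiling alkyne is kept in a closed vessel.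

Step 2
Reactants: 4 syringaldehyde (4-hydroxy-3,5-dimethoxybenzaldehyde)
Product: 5 4-(benzyloxy)-3,5-dimethoxybenzaldehyde
Conditions: BnBr, K2CO3, DMF, 60 °C
Reagents that add atoms: benzyl bromide, BrCc1ccccc1
Why: Williamson ether synthesis on the phenoxide; the aldehyde and methyl ethers are inert to carbonate, and the phenol, though flanked by two methoxy groups, is readily O-alkylated by a reactive benzylic halide.

Step 3
Reactants: 5 4-(benzyloxy)-3,5-dimethoxybenzaldehyde
Product: 6 [4-(benzyloxy)-3,5-dimethoxyphenyl]methanol
Conditions: NaBH4, MeOH, 0 °C to rt
Reagents that add atoms: none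
Why: Borohydride reduction of an aryl aldehyde to the primary benzylic alcohol; nothing else in the molecule is reducible under these conditions.

Step 4
Reactants: 6 [4-(benzyloxy)-3,5-dimethoxyphenyl]methanol
Product: 7 2-(benzyloxy)-5-(bromomethyl)-1,3-dimethoxybenzene
Conditions: PBr3 (0.4 equiv), CH2Cl2, 0 °C
Reagents that add atoms: phosphorus tribromide, BrP(Br)Br
Why: Bromination of a primary benzylic alcohol with PBr3 through the phosphite ester and SN2 displacement by bromide; brief exposure at 0 °C should leave the aryl benzyl ether intact, and the bromide is to be used promptly.

Step 5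
Reactants: 3 (Z)-2,3-bis(4,4,5,5-tetramethyl-1,3,2-dioxaborolan-2-yl)but-2-ene; 7 2-(benzyloxy)-5-(bromomethyl)-1,3-dimethoxybenzene (2.3 equiv)
Product: 9 (Z)-1,4-bis[4-(benzyloxy)-3,5-dimethoxyphenyl]-2,3-dimethylbut-2-ene, via mono-benzylated alkenyl boronate 8 (not isolated)
Conditions: PdCl2(dppf)·CH2Cl2 (5 mol %), Cs2CO3, 1,4-dioxane/H2O (10:1), 80 °C
Reagents that add atoms: none
Why: This is a Suzuki–Miyaura coupling run twice on one alkene: Pd(0) adds oxidatively to the benzylic C–Br bond of 7, the base-activated alkenyl–boron bond of 3 transmetalates to benzylpalladium(II) with retention at the sp2 carbon, and reductive elimination forms C7–C8; the same cycle on boronate 8 forms C7′–C8′. The closest known reaction type is the cross-coupling of cis-1,2-bis(boryl)alkenes obtained by alkyne diboration with organic halides, benzyl halides included. No ring closes and no stereocentre is formed; the only stereochemical element is the Z geometry of the tetrasubstituted alkene, which is inherited from the cis-diboration (8 is formally E only because boron ranks below carbon; the two methyls stay cis throughout). The step needs retention of geometry in both transmetalations and completion of the second, more hindered coupling. Retention is secured by the stereoretentive nature of alkenyl–boron transmetalation and by the absence of β-hydrogens in the benzylpalladium intermediate, which gives no palladium hydride and hence no alkene migration or E/Z equilibration. The symmetry of 3 removes any regiochemical question. An excess of 7, a chelating ferrocenyl diphosphine that resists benzylation, and a strong carbonate base in wet dioxane are chosen to push the hindered boronate 8 on to 9.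

Step 6
Reactants: 9 (Z)-1,4-bis[4-(benzyloxy)-3,5-dimethoxyphenyl]-2,3-dimethylbut-2-ene
Product: 10 (2R,3S)-1,4-bis[4-(benzyloxy)-3,5-dimethoxyphenyl]-2,3-dimethylbutane (meso)
Conditions: H2 (50 bar), [Ir(cod)(PCy3)(py)]BArF (5 mol %), CH2Cl2, rt
Reagents that add atoms: none
Why: Homogeneous hydrogenation with a cationic iridium(I) catalyst of the Crabtree type, a class that reduces unfunctionalised tetrasubstituted alkenes; both hydrogens come from one metal centre onto one face, so the Z-alkene can give only the meso (2R,3S) pair at C8/C8′. High hydrogen pressure in a non-coordinating solvent should keep insertion and reductive elimination faster than β-hydride elimination, and benzyl ethers and arenes are not touched.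

Step 7
Reactants: 10 (2R,3S)-1,4-bis[4-(benzyloxy)-3,5-dimethoxyphenyl]-2,3-dimethylbutane (meso)
Product: 11 4,4′-[(2R,3S)-2,3-dimethylbutane-1,4-diyl]bis(2,6-dimethoxyphenol) (meso; target)
Conditions: H2 (1 atm), 10% Pd/C, EtOAc/MeOH, rt
Reagents that add atoms: none
Why: Hydrogenolysis of two aryl benzyl ethers over palladium on carbon under neutral conditions; the saturated chain has no position that can epimerise, so the meso configuration is carried through unchanged.

## Compound list

1 | 2-butyne | CC#CC | starting material
2 | bis(pinacolato)diboron | CC1(C)OB(OC1(C)C)B1OC(C)(C)C(C)(C)O1 | starting material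
3 | (Z)-2,3-bis(4,4,5,5-tetramethyl-1,3,2-dioxaborolan-2-yl)but-2-ene | C/C(B1OC(C)(C)C(C)(C)O1)=C(\C)B1OC(C)(C)C(C)(C)O1 | intermediate
4 | syringaldehyde (4-hydroxy-3,5-dimethoxybenzaldehyde) | COc1cc(C=O)cc(OC)c1O | starting material
5 | 4-(benzyloxy)-3,5-dimethoxybenzaldehyde | COc1cc(C=O)cc(OC)c1OCc1ccccc1 | intermediate
6 | [4-(benzyloxy)-3,5-dimethoxyphenyl]methanol | COc1cc(CO)cc(OC)c1OCc1ccccc1 | intermediate
7 | 2-(benzyloxy)-5-(bromomethyl)-1,3-dimethoxybenzene | COc1cc(CBr)cc(OC)c1OCc1ccccc1 | intermediate
8 | 2-[(2E)-4-[4-(benzyloxy)-3,5-dimethoxyphenyl]-3-methylbut-2-en-2-yl]-4,4,5,5-tetramethyl-1,3,2-dioxaborolane (methyl groups cis) | C/C(Cc1cc(OC)c(OCc2ccccc2)c(OC)c1)=C(\C)B1OC(C)(C)C(C)(C)O1 | intermediate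
9 | (Z)-1,4-bis[4-(benzyloxy)-3,5-dimethoxyphenyl]-2,3-dimethylbut-2-ene | C/C(Cc1cc(OC)c(OCc2ccccc2)c(OC)c1)=C(\C)Cc1cc(OC)c(OCc2ccccc2)c(OC)c1 | intermediate
10 | (2R,3S)-1,4-bis[4-(benzyloxy)-3,5-dimethoxyphenyl]-2,3-dimethylbutane (meso) | COc1cc(C[C@@H](C)[C@@H](C)Cc2cc(OC)c(OCc3ccccc3)c(OC)c2)cc(OC)c1OCc1ccccc1 | intermediate
11 | 4,4′-[(2R,3S)-2,3-dimethylbutane-1,4-diyl]bis(2,6-dimethoxyphenol) (meso) | COc1cc(C[C@@H](C)[C@@H](C)Cc2cc(OC)c(O)c(OC)c2)cc(OC)c1O | target

## Step count and risks

Total: 7 steps. Longest linear sequence: 6 steps (4 → 5 → 6 → 7 → 9 → 10 → 11, steps 2 to 7). Step 1 is a one-step branch that joins at step 5.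

**Step 5 (key step).**
- What may go wrong: the reaction may stall after the first benzylation, because transmetalation of the now tetrasubstituted and more hindered alkenyl boronate is slow. Meanwhile the benzyl bromide is consumed by homocoupling and hydrolysis, and the remaining C–B bond by protodeboronation.
- Fallback: it sets out from 3 and 7 and comes back at 9. It reverses the polarity of the second bond formation.
  - With one equivalent of 7 the coupling is stopped at 8, which is isolated this time.
  - Ipso-iododeboronation of 8 (NaOH, then I2, THF, 0 °C), expected to proceed with retention, gives the alkenyl iodide 2-(benzyloxy)-5-[(2Z)-3-iodo-2-methylbut-2-en-1-yl]-1,3-dimethoxybenzene F1.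
  - Zinc insertion into a second portion of 7 (Zn dust, LiCl, THF) gives [4-(benzyloxy)-3,5-dimethoxybenzyl]zinc bromide F2.
  - Negishi coupling of F1 with F2 (Pd(PPh3)4, THF, rt to 50 °C) should give 9. The slow boron transmetalation is replaced by a fast zinc one.

**Step 6.**
- What may go wrong: reversible insertion and β-hydride elimination at iridium may move the double bond into conjugation with an arene, or into a methyl group, before the second hydrogen is delivered. That would erode the meso relationship. The catalyst may also deactivate before the hindered alkene is fully consumed.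
- Fallback: it sets out from 9 and comes back at 10, and makes no new compound (F0). Diimide, generated in the flask from 4-methylbenzenesulfonohydrazide and sodium acetate in refluxing DME/water and applied in repeated charges, transfers both hydrogens in one concerted, metal-free, suprafacial step. It cannot isomerise the alkene. Tetrasubstituted alkenes are slow acceptors, so a large excess is to be expected.

**Step 4.**
- What may go wrong: hydrogen bromide formed during bromination may cleave the benzyl ether. The electron-rich benzyl bromide may also be lost to hydrolysis or self-alkylation of its own ring during isolation and storage.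
- Fallback: it sets out from 6 and comes back at 9, bypassing 7. It changes the class of electrophile.
  - Phosphorylation of 6 (diethyl chlorophosphate, Et3N, DMAP, CH2Cl2, 0 °C) gives diethyl [4-(benzyloxy)-3,5-dimethoxyphenyl]methyl phosphate F3. F3 is made under basic conditions and is not a strong alkylating agent.
  - F3 is then used in place of 7 in a palladium-catalysed Suzuki–Miyaura coupling with 3 (Pd(OAc)2, PPh3, K3PO4, toluene/H2O, 90 °C). This should lead through 8 to 9.

## Further compounds

F1 | step 5 | 2-(benzyloxy)-5-[(2Z)-3-iodo-2-methylbut-2-en-1-yl]-1,3-dimethoxybenzene | C/C(Cc1cc(OC)c(OCc2ccccc2)c(OC)c1)=C(\C)I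
F2 | step 5 | [4-(benzyloxy)-3,5-dimethoxybenzyl]zinc bromide | COc1cc(C[Zn]Br)cc(OC)c1OCc1ccccc1
F0 | step 6 | none | none
F3 | step 4 | diethyl [4-(benzyloxy)-3,5-dimethoxyphenyl]methyl phosphate | CCOP(=O)(OCC)OCc1cc(OC)c(OCc2ccccc2)c(OC)c1
A1 | alternative 1 | 5-[4-(benzyloxy)-3,5-dimethoxyphenyl]furan-2(5H)-one (racemic) | O=C1C=CC(c2cc(OC)c(OCc3ccccc3)c(OC)c2)O1
A2 | alternative 1 | 3,4-trans-4,5-trans-3-[4-(benzyloxy)-3,5-dimethoxybenzyl]-5-[4-(benzyloxy)-3,5-dimethoxyphenyl]-4-methyldihydrofuran-2(3H)-one (racemic, one enantiomer drawn) | O=C1O[C@H](c2cc(OC)c(OCc3ccccc3)c(OC)c2)[C@@H](C)[C@@H]1Cc1cc(OC)c(OCc2ccccc2)c(OC)c1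
A3 | alternative 2 | (Z)-1,4-bis[4-(benzyloxy)-3,5-dimethoxyphenyl]but-2-ene | COc1cc(C/C=C\Cc2cc(OC)c(OCc3ccccc3)c(OC)c2)cc(OC)c1OCc1ccccc1
A4 | alternative 2 | meso-2,3-bis(4,4,5,5-tetramethyl-1,3,2-dioxaborolan-2-yl)-1,4-bis[4-(benzyloxy)-3,5-dimethoxyphenyl]butane | COc1cc(C[C@@H](B2OC(C)(C)C(C)(C)O2)[C@@H](B2OC(C)(C)C(C)(C)O2)Cc2cc(OC)c(OCc3ccccc3)c(OC)c2)cc(OC)c1OCc1ccccc1
A5 | alternative 2 | meso-1,4-bis(pinacolboryl)-2,3-bis[4-(benzyloxy)-3,5-dimethoxybenzyl]butane | COc1cc(C[C@@H](CB2OC(C)(C)C(C)(C)O2)[C@@H](CB2OC(C)(C)C(C)(C)O2)Cc2cc(OC)c(OCc3ccccc3)c(OC)c2)cc(OC)c1OCc1ccccc1
A6 | alternative 3 | [4-(benzyloxy)-3,5-dimethoxyphenyl]magnesium bromide | COc1cc([Mg]Br)cc(OC)c1OCc1ccccc1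
A7 | alternative 3 | meso-2,3-dimethylbutane-1,4-diyl bis(4-methylbenzenesulfonate) | Cc1ccc(cc1)S(=O)(=O)OC[C@@H](C)[C@@H](C)COS(=O)(=O)c1ccc(C)cc1
A8 | alternative 3 | meso-1,4-bis[4-(benzyloxy)-3,5-dimethoxyphenyl]-2,3-dimethylbutane (identical with 10) | COc1cc(C[C@@H](C)[C@@H](C)Cc2cc(OC)c(OCc3ccccc3)c(OC)c2)cc(OC)c1OCc1ccccc1
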